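Everything rests on disconnecting ring A of the decalin by a [3+3] Michael–aldol (Robinson-type) annulation. The feature exploited is that the gem-dimethyl carbon C4 and the ring-fusion alkene carbon C10 (halimane numbering) are 1,3-related through the fusion methine C5, i.e. they are the β-carbon and the carbonyl carbon of a 2-isopropylidenecyclohexanone. Ethyl acetoacetate delivers C1–C3 and, in one operation, makes the C3–C4 bond by conjugate addition and the C1=C10 bond by aldol condensation while fixing C5. The precursor is (R)-pulegone carrying the C9 quaternary centre (methyl plus carboxylic acid side chain) from two α′-alkylations; desulfurisation and opening of (R)-glycidyl acetate complete the glyceride.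

Key step: step 6

Remark: ring B is C5–C10 (C8 the methyl-bearing methine, C9 the quaternary carbon), C1–C3 are the remaining ring A carbons and C11–C15 the side chain; compounds 1, 4 and 14 are taken as commercial single enantiomers.

Step 1
Reactants: 1 methyl (R)-3-methylglutarate
Product: 2 methyl (3R)-5-hydroxy-3-methylpentanoate
Conditions: BH3·SMe2, THF, 0 °C to rt; MeOH quench
Reagents that add atoms: none
Why: Borane reduces the free carboxylic acid far faster than the methyl ester (chemoselective borane reduction of a half-ester), and the stereocentre is not involved.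

Step 2
Reactants: 2 methyl (3R)-5-hydroxy-3-methylpentanoate
Product: 3 methyl (3S)-5-iodo-3-methylpentanoate
Conditions: I2, PPh3, imidazole, CH2Cl2, 0 °C to rt (crude 2 used at once)
Reagents that add atoms: iodine, II
Why: Appel-type iodination converts the primary alcohol into the iodide under neutral conditions before the hydroxy ester can lactonise (the descriptor changes only because iodine raises the priority of that arm).

Step 3
Reactants: 4 (R)-pulegone; 3 methyl (3S)-5-iodo-3-methylpentanoate
Product: 5 methyl (3R)-3-methyl-5-[(6R)-6-methyl-2-oxo-3-(propan-2-ylidene)cyclohexyl]pentanoate (both epimers at ring carbon 1)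
Conditions: LiN(i-Pr)2 (LDA, 1.1 equiv to 4), THF, −78 °C; then 3 (0.8 equiv), DMPU, −78 to 0 °C
Reagents that add atoms: none
Why: LDA deprotonates pulegone kinetically at the α′-methylene rather than at the allylic methyl groups and the lithium enolate is alkylated by the unhindered primary iodide (SN2 enolate alkylation), the configuration of the new tertiary centre being irrelevant because it is enolised again in step 5.

Step 4
Reactants: 5 methyl (3R)-3-methyl-5-[(6R)-6-methyl-2-oxo-3-(propan-2-ylidene)cyclohexyl]pentanoate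
Product: 6 (3R)-3-methyl-5-[(6R)-6-methyl-2-oxo-3-(propan-2-ylidene)cyclohexyl]pentanoic acid (both epimers at ring carbon 1)
Conditions: LiOH, THF/MeOH/H2O, rt; then aq. HCl
Reagents that add atoms: lithium hydroxide, [Li+].[OH-]
Why: Ester saponification leaves the hindered enone untouched and gives the acid, which as its lithium carboxylate is neither electrophilic nor readily enolised during the next enolate alkylation.

Step 5
Reactants: 6 (3R)-3-methyl-5-[(6R)-6-methyl-2-oxo-3-(propan-2-ylidene)cyclohexyl]pentanoic acid
Product: 7 (3R)-5-[(1R,6R)-1,6-dimethyl-2-oxo-3-(propan-2-ylidene)cyclohexyl]-3-methylpentanoic acid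
Conditions: LDA (2.2 equiv), THF, −78 to −40 °C; MeI, DMPU, −78 to −20 °C; aq. HCl work-up
Reagents that add atoms: iodomethane, CI
Why: The first equivalent of LDA forms the carboxylate and the second the tetrasubstituted α′-enolate, which is C-methylated (enolate alkylation) on the face anti to the neighbouring pseudoaxial ring methyl group, so the new methyl is trans to it and the quaternary centre is (R).

Step 6
Reactants: 7 (3R)-5-[(1R,6R)-1,6-dimethyl-2-oxo-3-(propan-2-ylidene)cyclohexyl]-3-methylpentanoic acid; 8 ethyl acetoacetate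
Product: 11 (3R)-3-methyl-5-[(1R,2R,4aS)-1,2,5,5-tetramethyl-7-oxo-1,2,3,4,4a,5,6,7-octahydronaphthalen-1-yl]pentanoic acid, via diketo ester Michael adduct 9 (not isolated), via bicyclic keto ester 10 (not isolated)
Conditions: 8 (3 equiv), NaOEt (4 equiv), EtOH, reflux; then 2 M aq. KOH, rt to 50 °C; then HCl to pH 2, 50 °C
Reagents that add atoms: none
Why: The sodium enolate of 8 adds 1,4 to the exocyclic isopropylidene enone of 7 (C3–C4 bond, creating the gem-dimethyl quaternary carbon), the enolate of the acetyl methyl group then attacks the ring ketone (C1–C10 bond) and the ketol loses water by E1cB to give the C1=C10 enone, after which mild saponification and decarboxylation of the β-keto ester remove the activating group. The closest known reaction is the Robinson-type [3+3] Michael–aldol annulation, precisely the classical condensation of pulegone itself with acetoacetic ester. Ring A is closed in a 6-(enolexo)-exo-trig aldol addition. The new stereocentre C5 is α to the ketone and therefore epimerisable until ring closure; only the epimer that has C4 equatorial in the ring B chair which also keeps the C8 methyl equatorial can place the new axial substituent on C10 without a syn-axial clash with that methyl, which should give the (S) configuration (H5 cis to the side chain, trans to the C9 methyl). The step needs 1,4- rather than 1,2-addition and a single mode of ring closure: the soft, stabilised donor secures the former, and the quaternary C9 (no α′-hydrogen) together with the 1,5-relationship of the two carbonyl groups leaves the six-membered closure as the only productive aldol pathway.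

Step 7
Reactants: 11 (3R)-3-methyl-5-[(1R,2R,4aS)-1,2,5,5-tetramethyl-7-oxo-1,2,3,4,4a,5,6,7-octahydronaphthalen-1-yl]pentanoic acid
Product: 12 (3R)-5-[(1R,2R,4aS)-7,7-(ethane-1,2-diyldisulfanediyl)-1,2,5,5-tetramethyl-1,2,3,4,4a,5,6,7-octahydronaphthalen-1-yl]-3-methylpentanoic acid (the spiro-1,3-dithiolane of 11)
Conditions: HSCH2CH2SH, BF3·OEt2, AcOH, rt
Reagents that add atoms: ethane-1,2-dithiol, SCCS
Why: Lewis-acid thioketalisation of a cyclohexenone, which for steroidal 4-en-3-ones proceeds without migration of the double bond, is favoured here because the fully substituted β-carbon suppresses conjugate thiol addition.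

Step 8
Reactants: 12 spiro-1,3-dithiolane of 11
Product: 13 (3R)-3-methyl-5-[(1R,2R,4aS)-1,2,5,5-tetramethyl-1,2,3,4,4a,5,6,7-octahydronaphthalen-1-yl]pentanoic acid
Conditions: Raney Ni (deactivated by brief reflux in acetone), EtOH, reflux
Reagents that add atoms: none
Why: Raney nickel hydrogenolysis of both C–S bonds (Mozingo desulfurisation) turns the thioketal carbon into CH2 and should leave the hindered trisubstituted alkene in place, so the enone oxygen is removed without transposition.

Step 9
Reactants: 14 (S)-glycidol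
Product: 15 (R)-glycidyl acetate, [(2R)-oxiran-2-yl]methyl acetate
Conditions: Ac2O, Et3N, DMAP (cat.), CH2Cl2, 0 °C
Reagents that add atoms: acetic anhydride, CC(=O)OC(C)=O
Why: DMAP-catalysed acylation of the primary alcohol leaves the epoxide and its stereocentre untouched (the descriptor changes only through the priority switch).

Step 10
Reactants: 13 (3R)-3-methyl-5-[(1R,2R,4aS)-1,2,5,5-tetramethyl-1,2,3,4,4a,5,6,7-octahydronaphthalen-1-yl]pentanoic acid; 15 (R)-glycidyl acetate
Product: 16 (2S)-3-(acetyloxy)-2-hydroxypropyl (3R)-3-methyl-5-[(1R,2R,4aS)-1,2,5,5-tetramethyl-1,2,3,4,4a,5,6,7-octahydronaphthalen-1-yl]pentanoate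
Conditions: 15 (1.3 equiv), racemic N,N′-bis(3,5-di-tert-butylsalicylidene)cyclohexane-1,2-diaminocobalt acetate (trivalent cobalt, 5 mol %), i-Pr2NEt, MTBE, rt
Reagents that add atoms: none
Why: Cobalt salen-catalysed addition of a carboxylic acid to a terminal epoxide occurs at the unsubstituted carbon, so the stereocentre is not a reacting atom and the secondary hydroxyl is liberated between the two ester groups with the (S) configuration.

Compound list
1 | methyl (R)-3-methylglutarate, (3R)-5-methoxy-3-methyl-5-oxopentanoic acid | COC(=O)C[C@H](C)CC(=O)O | starting material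
2 | methyl (3R)-5-hydroxy-3-methylpentanoate | COC(=O)C[C@H](C)CCO | intermediate
3 | methyl (3S)-5-iodo-3-methylpentanoate | COC(=O)C[C@H](C)CCI | intermediate
4 | (R)-(+)-pulegone, (5R)-5-methyl-2-(propan-2-ylidene)cyclohexan-1-one | C[C@@H]1CCC(=C(C)C)C(=O)C1 | starting material
5 | methyl (3R)-3-methyl-5-[(6R)-6-methyl-2-oxo-3-(propan-2-ylidene)cyclohexyl]pentanoate, both epimers at ring carbon 1 | COC(=O)C[C@H](C)CCC1C(=O)C(=C(C)C)CC[C@H]1C | intermediate
6 | (3R)-3-methyl-5-[(6R)-6-methyl-2-oxo-3-(propan-2-ylidene)cyclohexyl]pentanoic acid, both epimers at ring carbon 1 | OC(=O)C[C@H](C)CCC1C(=O)C(=C(C)C)CC[C@H]1C | intermediate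
7 | (3R)-5-[(1R,6R)-1,6-dimethyl-2-oxo-3-(propan-2-ylidene)cyclohexyl]-3-methylpentanoic acid | OC(=O)C[C@H](C)CC[C@@]1(C)C(=O)C(=C(C)C)CC[C@H]1C | intermediate
8 | ethyl acetoacetate (ethyl 3-oxobutanoate) | CCOC(=O)CC(C)=O | starting material
9 | (3R)-5-[(1R,6R)-3-(3-ethoxycarbonyl-2-methyl-4-oxopentan-2-yl)-1,6-dimethyl-2-oxocyclohexyl]-3-methylpentanoic acid, Michael adduct, epimers at ring carbon 3 and at the acetoacetate carbon | OC(=O)C[C@H](C)CC[C@@]1(C)C(=O)C(CC[C@H]1C)C(C)(C)C(C(C)=O)C(=O)OCC | intermediate
10 | (3R)-5-[(1R,2R,4aS)-6-ethoxycarbonyl-1,2,5,5-tetramethyl-7-oxo-1,2,3,4,4a,5,6,7-octahydronaphthalen-1-yl]-3-methylpentanoic acid, epimers at ring carbon 6 | OC(=O)C[C@H](C)CC[C@@]1(C)C2=CC(=O)C(C(=O)OCC)C(C)(C)[C@@H]2CC[C@H]1C | intermediate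
11 | (3R)-3-methyl-5-[(1R,2R,4aS)-1,2,5,5-tetramethyl-7-oxo-1,2,3,4,4a,5,6,7-octahydronaphthalen-1-yl]pentanoic acid | OC(=O)C[C@H](C)CC[C@@]1(C)C2=CC(=O)CC(C)(C)[C@@H]2CC[C@H]1C | intermediate
12 | (3R)-5-[(1R,2R,4aS)-7,7-(ethane-1,2-diyldisulfanediyl)-1,2,5,5-tetramethyl-1,2,3,4,4a,5,6,7-octahydronaphthalen-1-yl]-3-methylpentanoic acid | OC(=O)C[C@H](C)CC[C@@]1(C)C2=CC3(SCCS3)CC(C)(C)[C@@H]2CC[C@H]1C | intermediate
13 | (3R)-3-methyl-5-[(1R,2R,4aS)-1,2,5,5-tetramethyl-1,2,3,4,4a,5,6,7-octahydronaphthalen-1-yl]pentanoic acid | OC(=O)C[C@H](C)CC[C@@]1(C)C2=CCCC(C)(C)[C@@H]2CC[C@H]1C | intermediate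
14 | (S)-glycidol, [(2S)-oxiran-2-yl]methanol | OC[C@H]1CO1 | starting material
15 | (R)-glycidyl acetate, [(2R)-oxiran-2-yl]methyl acetate | CC(=O)OC[C@H]1CO1 | intermediate
16 | (2S)-3-(acetyloxy)-2-hydroxypropyl (3R)-3-methyl-5-[(1R,2R,4aS)-1,2,5,5-tetramethyl-1,2,3,4,4a,5,6,7-octahydronaphthalen-1-yl]pentanoate | CC(=O)OC[C@H](O)COC(=O)C[C@H](C)CC[C@@]1(C)C2=CCCC(C)(C)[C@@H]2CC[C@H]1C | target

Total step count: 10. Longest linear sequence: 9 steps (steps 1–8 and 10, from 1 to 16).

Steps most likely to fail

Step 6. The conjugate addition to the fully substituted β-carbon may stay on the side of the starting materials (retro-Michael), and ring closure onto the ketone flanked by the quaternary carbon may be slow, so that self-condensation of 8 and deconjugation of 7 take over; prolonged base could also epimerise C5 through the dienolate. The fallback makes the two bonds in separate operations and sets out from 7. TiCl4 (2.5 equiv, the carboxyl group being held as its titanium carboxylate) and 2-(trimethylsilyloxy)propene in CH2Cl2 at −78 °C should effect a Mukaiyama–Michael addition, which does not depend on an unfavourable enolate equilibrium. This should give the 1,5-diketone (3R)-5-[(1R,6R)-1,6-dimethyl-3-(2-methyl-4-oxopentan-2-yl)-2-oxocyclohexyl]-3-methylpentanoic acid F1. Pyrrolidine/AcOH in toluene (or KOH in MeOH) then closes ring A by intramolecular aldol condensation, and the route is rejoined at 11.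

Step 5. The small electrophile may discriminate poorly between the two faces of the tetrasubstituted enolate, and part of the base may be diverted to the allylic methyl groups. The fallback uses a bulkier, more reactive methyl surrogate and sets out from 6. Its dianion (LDA, 2.2 equiv) is alkylated with iodomethyl phenyl sulfide to give (3R)-3-methyl-5-[(1S,6R)-6-methyl-2-oxo-1-(phenylsulfanylmethyl)-3-(propan-2-ylidene)cyclohexyl]pentanoic acid F2. The conditions of step 6 (with 8) should convert it into the enone (3R)-3-methyl-5-[(1S,2R,4aS)-2,5,5-trimethyl-7-oxo-1-(phenylsulfanylmethyl)-1,2,3,4,4a,5,6,7-octahydronaphthalen-1-yl]pentanoic acid F3, and the conditions of step 7 into its spiro-1,3-dithiolane F4. The Raney Ni treatment of step 8 then cleaves all three C–S bonds, turning the phenylsulfanylmethyl group into the C9 methyl group, and the route is rejoined at 13.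

Step 10. The acetyl or the diterpenoyl group may migrate to the liberated secondary hydroxyl, and some opening may occur at the internal epoxide carbon, giving regioisomeric diesters that are hard to separate. The fallback builds the glyceride from a protected glycerol and sets out from 13. Steglich esterification (DCC, DMAP, CH2Cl2) with (R)-solketal should give [(4S)-2,2-dimethyl-1,3-dioxolan-4-yl]methyl (3R)-3-methyl-5-[(1R,2R,4aS)-1,2,5,5-tetramethyl-1,2,3,4,4a,5,6,7-octahydronaphthalen-1-yl]pentanoate F5. Acetonide cleavage (Dowex 50W in its acid form, MeOH/H2O, rt) should give the monoacylglycerol (2S)-2,3-dihydroxypropyl (3R)-3-methyl-5-[(1R,2R,4aS)-1,2,5,5-tetramethyl-1,2,3,4,4a,5,6,7-octahydronaphthalen-1-yl]pentanoate F6. Acetylation of the primary hydroxyl alone with vinyl acetate and immobilised Candida antarctica lipase B then rejoins the route at 16.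

Further compounds
F1 | step 6 | (3R)-5-[(1R,6R)-1,6-dimethyl-3-(2-methyl-4-oxopentan-2-yl)-2-oxocyclohexyl]-3-methylpentanoic acid, epimers at ring carbon 3 | OC(=O)C[C@H](C)CC[C@@]1(C)C(=O)C(CC[C@H]1C)C(C)(C)CC(C)=O
F2 | step 5 | (3R)-3-methyl-5-[(1S,6R)-6-methyl-2-oxo-1-(phenylsulfanylmethyl)-3-(propan-2-ylidene)cyclohexyl]pentanoic acid | OC(=O)C[C@H](C)CC[C@@]1(CSc2ccccc2)C(=O)C(=C(C)C)CC[C@H]1C
F3 | step 5 | (3R)-3-methyl-5-[(1S,2R,4aS)-2,5,5-trimethyl-7-oxo-1-(phenylsulfanylmethyl)-1,2,3,4,4a,5,6,7-octahydronaphthalen-1-yl]pentanoic acid | OC(=O)C[C@H](C)CC[C@@]1(CSc3ccccc3)C2=CC(=O)CC(C)(C)[C@@H]2CC[C@H]1C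
F4 | step 5 | (3R)-5-[(1S,2R,4aS)-7,7-(ethane-1,2-diyldisulfanediyl)-2,5,5-trimethyl-1-(phenylsulfanylmethyl)-1,2,3,4,4a,5,6,7-octahydronaphthalen-1-yl]-3-methylpentanoic acid | OC(=O)C[C@H](C)CC[C@@]1(CSc3ccccc3)C2=CC4(SCCS4)CC(C)(C)[C@@H]2CC[C@H]1C
F5 | step 10 | [(4S)-2,2-dimethyl-1,3-dioxolan-4-yl]methyl (3R)-3-methyl-5-[(1R,2R,4aS)-1,2,5,5-tetramethyl-1,2,3,4,4a,5,6,7-octahydronaphthalen-1-yl]pentanoate | CC1(C)OC[C@H](O1)COC(=O)C[C@H](C)CC[C@@]2(C)C3=CCCC(C)(C)[C@@H]3CC[C@H]2C
F6 | step 10 | (2S)-2,3-dihydroxypropyl (3R)-3-methyl-5-[(1R,2R,4aS)-1,2,5,5-tetramethyl-1,2,3,4,4a,5,6,7-octahydronaphthalen-1-yl]pentanoate | OC[C@H](O)COC(=O)C[C@H](C)CC[C@@]1(C)C2=CCCC(C)(C)[C@@H]2CC[C@H]1C
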